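If the catalyst kept working, the flask (the dusk run, followed on) could run until the coupling partner gives out, at 90.0% target, since the partner is the limiting reagent. If it stopped at the last reading, target would stay at 55%. The real flask lies between, and the readings say where.

| setting | dusk | midnight | flask |
|---|---|---|---|
| starting material | 0.10 M | 0.10 M | 0.10 M |
| coupling partner | 0.090 M | 0.14 M | 0.0900 M |
| free catalyst | 1.4 mM | 1.4 mM | 1.4 mM |
| temperature | 100 °C | 106 °C | 100 °C |
| remark | the very flask that is asked about, followed so far | run made earlier |  |
| time |  |  | 8.0 d |

| run | time / h | target / % | starting material / % |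
|---|---|---|---|
| dusk | 10.0 | 25 | 75 |
| dusk | 20.0 | 32 | 70 |
| dusk | 30.0 | 37 | 65 |
| dusk | 60.0 | 45 | 52 |
| dusk | 120 | 55 | 45 |
| midnight | 2.00 | 11 | 90 |
| midnight | 4.00 | 18 | 82 |
| midnight | 6.00 | 21 | 78 |
| midnight | 8.00 | 25 | 74 |
| midnight | 10.0 | 30 | 67 |

(standard deviation of a reading: 1.5 percentage points)

- Thursday's: change nothing and wait 2.5 d more
- Wednesday's: at 8.0 d add free catalyst, 100% of the amount charged, then wait 2.5 d
- Tuesday's: at 8.0 d raise the temperature by 15 K, then wait 2.5 d
- Friday's: at 8.0 d add coupling partner, 100% of the amount charged, then wait 2.5 d
- Saturday's: at 8.0 d take out 90% of the target then present, then wait 2.5 d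

* target, in percent of the starting material first charged, at 8.0 d
* which option adds most target ("none" when 2 percentage points or less is all one gets) (Thursday's / Wednesday's / Tuesday's / Friday's / Saturday's / none)
* target present, with what was taken out counted in, in percent of the starting material first charged, after Wednesday's
* target present, with what was taken out counted in, in percent of the starting material first charged, after Saturday's

- what is taken out of target is counted as made
- additions bring no volume worth counting

In the dusk run target rose by 25% in the first 10.0 h and by 10 percentage points over the last 60.0 h, with 45% starting material still there. Target and starting material add up to about the whole charge, so we follow the starting material. As read, it loses a nearly fixed share each time the clock doubles. We name the slope of ln(starting material left) against ln(time) the ageing exponent, 0.206, so each doubling keeps a factor of 0.867. This is what a catalyst that wears out with its age would show, and we commit to that reading.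

Our reckoning carries the last reading forward to 40.9% starting material, so 59.1% target. Waiting adds 2.2 points. Taking out target leaves the clock running, so Saturday's adds the same, for 61.3%. A fresh catalyst charge restarts the clock. The dusk run kept 52% after a time equal to the wait, so we reckon that Wednesday's leaves 21.2% and gives 78.8% target. Our pick is Wednesday's.

The forecast reads the dusk run otherwise: “That points to target inhibition”. It gave 62% now, 69% after Wednesday's and 74% after Saturday's, and it picked Saturday's.

The flask gives 57.2% now, 74.6% after Wednesday's and 59.7% after Saturday's, and the best option is Wednesday's.

    coupling partner + free catalyst → catalyst intermediate A (k = 4700 M⁻¹ h⁻¹, Ea = 50.0 kJ mol⁻¹)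
    starting material + catalyst intermediate A → catalyst intermediate B (k = 37.4 M⁻¹ h⁻¹, Ea = 76.0 kJ mol⁻¹)
    catalyst intermediate B → free catalyst + target (k = 125 h⁻¹, Ea = 100 kJ mol⁻¹)
    2 catalyst intermediate A → spent catalyst (k = 83.5 M⁻¹ h⁻¹, Ea = 59.0 kJ mol⁻¹)
    target + free catalyst ⇌ isomer of the product + free catalyst, rate k5*[free catalyst]*[target] forward; the back reaction follows from the equilibrium constant (K = 2.20, k = 117 M⁻¹ h⁻¹, Ea = 55.0 kJ mol⁻¹, ΔH = −29.0 kJ mol⁻¹)
    (constants at 100 °C)

At 14.8 h, catalyst intermediate A went on with starting material 50 times as fast as it paired into spent catalyst. Even so, spent catalyst stood at 97.7% by 192 h. From the 41.9% starting material there, the exponent gives 2.3 points for waiting, and Thursday's adds 2.4 points.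

For the flask kept at 75 °C, scaling the exponent by the ratio of the onward and pairing constants gives 0.139. Its catalyst age by the pairing constant is 12.5, so we reckon 70.4% starting material remaining. That flask holds 68% starting material and 31.9% target.

The readings were computed on assumed constants; noise was put on by code.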